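**Plan**

1. The target is an 18-membered macrocycle of four benzene rings with one S carbinol centre: ring A (carbinol carbon at C1, aryloxy at C3, OH at C4 and C5), ring B (para O / CH2CH2), ring C (C1 chain, C2 ether oxygen, C3 OH) and ring D (O and CH2 meta).
2. Enabling feature: ring D carries its oxygen and its CH2 in a 1,3-relationship, the pattern of C3 and C5 of a 5-substituted cyclohexane-1,3-dione. The ring C O2, flanked by the C3 hydroxyl and the C1 CH2CH2 chain, makes the most hindered ether. The O2(ring C)–C(ring D) bond is therefore cut first, onto a 3-chlorocyclohex-2-enone standing in for ring D.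
3. Further cuts: the dione ring (Michael–Claisen with diethyl malonate), the enone C=C (cross-metathesis), the carbinol–CH2 bond (allylboration of the ring A aldehyde), the ring B–CH2 bond (B-alkyl Suzuki–Miyaura) and the ring A O–ring B bond (Ullmann).
4. Forward: rings A, B and C are joined as an open chain, the side chain and the cyclohexanedione are built on ring A, the macrocycle closes by phenoxide addition–elimination, ring D is aromatised and deoxygenated, and the protecting groups are removed.
5. Stereochemistry: the S centre is set by reagent-controlled Brown allylboration with the (+)-α-pinene-derived borane and is only carried afterwards. The extra ring CH centre of the enone is an epimer mixture that disappears on aromatisation.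

Key step: step 13

Abbreviations in the names: Ar = 7-(4-{2-[3-(benzyloxy)-2-(4-methoxybenzyloxy)phenyl]ethyl}phenoxy)-2,2-diphenyl-1,3-benzodioxol-5-yl (ring A as its diphenylmethylene ketal, bound through oxygen to ring B and through CH2CH2 to ring C, which carries 3-OBn and 2-OPMB); Ar′ = the same group with a free 2-OH on ring C; TIPS = triisopropylsilyl.

Remark on the chemistry: the ring carbons of the ring D precursor are carried as epimer mixtures in 17–19 and 21–26; they become achiral when ring D is aromatised in step 14, so only the S carbinol centre has to be controlled.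

**Route**

Step 1
Reactants: 1 2,3-dihydroxybenzaldehyde
Product: 2 3-(benzyloxy)-2-hydroxybenzaldehyde
Conditions: NaH (2.2 equiv), DMSO/THF, rt; BnBr (1.0 equiv); aq. HCl work-up
Reagents that add atoms: benzyl bromide, BrCc1ccccc1
Why: Williamson etherification of the dianion, in which the 3-phenoxide, neither conjugated to nor chelated by the formyl group, is the more nucleophilic oxygen and is benzylated selectively.

Step 2
Reactants: 2 3-(benzyloxy)-2-hydroxybenzaldehyde
Product: 3 3-(benzyloxy)-2-[(4-methoxybenzyl)oxy]benzaldehyde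
Conditions: PMBCl, K2CO3, Bu4NI (cat.), DMF, 60 °C
Reagents that add atoms: 4-methoxybenzyl chloride, COc1ccc(CCl)cc1
Why: Williamson etherification of the remaining ortho-hydroxyl gives a PMB ether that survives base, boranes, metathesis and alkoxide and can later be removed oxidatively beside benzyl ethers.

Step 3
Reactants: 3 3-(benzyloxy)-2-[(4-methoxybenzyl)oxy]benzaldehyde
Product: 4 1-(benzyloxy)-3-ethenyl-2-[(4-methoxybenzyl)oxy]benzene
Conditions: Ph3PCH3Br, KOtBu, THF, 0 °C → rt
Reagents that add atoms: methyltriphenylphosphonium bromide, C[P+](c1ccccc1)(c1ccccc1)c1ccccc1.[Br-]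
Why: Wittig methylenation of an aryl aldehyde with the non-stabilised ylide gives the styrene needed for hydroboration.

Step 4
Reactants: 5 3,4,5-trihydroxybenzaldehyde
Product: 6 7-hydroxy-2,2-diphenyl-1,3-benzodioxole-5-carbaldehyde
Conditions: Ph2CCl2, Ph2O, 175 °C
Reagents that add atoms: dichlorodiphenylmethane, ClC(Cl)(c1ccccc1)c1ccccc1
Why: Acetalisation of a catechol pair with a gem-dichloride; the diphenylmethylene bridge can only span two adjacent hydroxyls and the two possible pairs are equivalent by symmetry, so one ketal with one free phenol results, removable at the end by hydrogenolysis.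

Step 5
Reactants: 6 7-hydroxy-2,2-diphenyl-1,3-benzodioxole-5-carbaldehyde; 7 1-bromo-4-iodobenzene
Product: 8 7-(4-bromophenoxy)-2,2-diphenyl-1,3-benzodioxole-5-carbaldehyde
Conditions: CuI (cat.), N,N-dimethylglycine·HCl, Cs2CO3, 1,4-dioxane, 90 °C; 7 in excess
Reagents that add atoms: none
Why: Ullmann diaryl ether synthesis, in which the C–I bond of 7 reacts before the C–Br bond, so that the bromide is kept for the next coupling.

Step 6
Reactants: 4 1-(benzyloxy)-3-ethenyl-2-[(4-methoxybenzyl)oxy]benzene; 8 7-(4-bromophenoxy)-2,2-diphenyl-1,3-benzodioxole-5-carbaldehyde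
Product: 10 bibenzyl aldehyde Ar–CHO, via alkylborane 9 (not isolated)
Conditions: 4, 9-BBN, THF, 0 °C → rt; then 8, Pd(dppf)Cl2 (cat.), aq. K3PO4, DMF, 50 °C
Reagents that add atoms: none
Why: Anti-Markovnikov hydroboration of the styrene followed by B-alkyl Suzuki–Miyaura coupling with the aryl bromide gives the saturated CH2CH2 bridge directly; the aldehyde is tolerated because all B–H is consumed before 8 is added and the base is mild.

Step 7
Reactants: 10 bibenzyl aldehyde Ar–CHO
Product: 12 (1S)-1-Ar-but-3-en-1-ol, via borinate ester 11 (not isolated)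
Conditions: (−)-Ipc2B(allyl) (the enantiomer made from (+)-α-pinene), Et2O, −78 °C; then NaOH, H2O2, 0 °C → rt
Reagents that add atoms: (−)-B-allyldiisopinocampheylborane, C=CCB([C@@H]1C[C@@H]2C[C@H]([C@H]1C)C2(C)C)[C@@H]1C[C@@H]2C[C@H]([C@H]1C)C2(C)C
Why: Brown asymmetric allylboration through a closed chair transition state, in which the isopinocampheyl groups derived from (+)-α-pinene deliver the allyl group to the Si face of the aryl aldehyde and so set the S carbinol centre.

Step 8
Reactants: 12 (1S)-1-Ar-but-3-en-1-ol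
Product: 13 (1S)-1-Ar-1-(triisopropylsilyloxy)but-3-ene
Conditions: TIPSOTf, 2,6-lutidine, CH2Cl2, 0 °C
Reagents that add atoms: triisopropylsilyl trifluoromethanesulfonate, CC(C)[Si](OS(=O)(=O)C(F)(F)F)(C(C)C)C(C)C
Why: Silylation of a secondary alcohol with a silyl triflate and a hindered base; the TIPS ether is chosen because it should withstand the alkoxide, hydroxide and mild acid of step 10 and the HCl of step 11 better than smaller silyl groups.

Step 9
Reactants: 13 (1S)-1-Ar-1-(triisopropylsilyloxy)but-3-ene; 14 methyl vinyl ketone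
Product: 15 (3E,6S)-6-Ar-6-(triisopropylsilyloxy)hex-3-en-2-one
Conditions: 14 (excess), second-generation Hoveyda–Grubbs catalyst RuCl2(H2IMes)(=CH-C6H4-2-OiPr) (cat.), CH2Cl2, 40 °C
Reagents that add atoms: none
Why: Olefin cross-metathesis of a terminal alkene with an electron-poor partner is selective for the cross product and the E enone and leaves ethers, ketal and silyl ether untouched.

Step 10
Reactants: 15 (3E,6S)-6-Ar-6-(triisopropylsilyloxy)hex-3-en-2-one; 16 diethyl malonate
Product: 20 5-[(2S)-2-Ar-2-(triisopropylsilyloxy)ethyl]cyclohexane-1,3-dione, via Michael adduct 17 (not isolated), via keto ester 18 (not isolated), via keto acid 19 (not isolated)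
Conditions: 16, NaOEt (cat.), EtOH, 0 °C → rt; then NaOEt (1.5 equiv), reflux; then aq. NaOH, 80 °C; then HCl to pH 3, 60 °C
Reagents that add atoms: none
Why: Michael addition of the malonate anion, Claisen (Dieckmann-type) cyclisation of the methyl ketone enolate onto an ester, saponification and decarboxylation of the β-keto acid is the classical dimedone-type synthesis of a 5-substituted cyclohexane-1,3-dione; the conjugate addition is run cold with catalytic base first so that it outruns γ-deprotonation of the enone.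

Step 11
Reactants: 20 5-[(2S)-2-Ar-2-(triisopropylsilyloxy)ethyl]cyclohexane-1,3-dione
Product: 21 3-chloro-5-[(2S)-2-Ar-2-(triisopropylsilyloxy)ethyl]cyclohex-2-en-1-one (both C5 epimers)
Conditions: (COCl)2, DMF (cat.), CH2Cl2, 0 °C → rt
Reagents that add atoms: oxalyl chloride, ClC(=O)C(=O)Cl
Why: Conversion of a cyclic 1,3-dione into its vinylogous acid chloride by chloroiminium (Vilsmeier-type) activation of the enol; both carbonyls of 20 give the same constitution, so only the two ring CH epimers arise.

Step 12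
Reactants: 21 3-chloro-5-[(2S)-2-Ar-2-(triisopropylsilyloxy)ethyl]cyclohex-2-en-1-one
Product: 22 3-chloro-5-[(2S)-2-Ar′-2-(triisopropylsilyloxy)ethyl]cyclohex-2-en-1-one (free ring C 2-OH; both C5 epimers)
Conditions: DDQ, CH2Cl2/pH 7 buffer, 0 °C → rt
Reagents that add atoms: none
Why: Oxidative cleavage of a 4-methoxybenzyl ether by DDQ (hydride abstraction from the electron-rich benzylic CH2, then hydrolysis of the oxocarbenium ion) is selective over plain benzyl ethers, the diphenylmethylene ketal, the silyl ether and the chloro-enone.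

Step 13
Reactants: 22 3-chloro-5-[(2S)-2-Ar′-2-(triisopropylsilyloxy)ethyl]cyclohex-2-en-1-one
Product: 23 macrocyclic 3-aryloxycyclohex-2-en-1-one (ring C O2 bonded to enone C3; enone C5 bears the CH2–CH(OTIPS)–ring A chain; S carbinol; both C5 epimers)
Conditions: Cs2CO3, DMF, 60 °C; 22 added by syringe pump over 12 h (final ca. 2 mM)
Reagents that add atoms: none
Why: The caesium phenoxide of the ring C 2-hydroxyl adds to the β-carbon (C3) of the vinylogous acid chloride and the enolate formed expels chloride, a conjugate addition–elimination that creates the O2(ring C)–C3 bond of the future ring D. The closest known reaction type is the base-mediated etherification of phenols with 3-chlorocyclohex-2-enones to 3-aryloxycyclohexenones, used here intramolecularly. The 18-membered ring closes in an 18-exo-trig addition onto an sp2 carbon of a flexible, non-planar six-membered ring that is far more electrophilic and less encumbered than any aryl halide a di-ortho-substituted phenol would otherwise have to attack. No stereocentre is formed: the S carbinol centre is a silylated spectator under these mildly basic conditions, and both ring CH epimers can cyclise and converge on aromatisation. The step needs attack by one oxygen only and ring closure in preference to oligomerisation; the first is secured because the ring C 2-OH is the only free hydroxyl (3-OH benzylated, ring A diol ketalised, carbinol silylated), the second by slow addition into dilute Cs2CO3/DMF so that each phenoxide meets its own chloro-enone. Because the chloro-enone derives from a dione whose two carbonyls lead to the same constitution, there is no regiochemical choice at the electrophile.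

Step 14
Reactants: 23 macrocyclic 3-aryloxycyclohex-2-en-1-one
Product: 27 macrocyclic phenol (ring D = 3-aryloxy-5-alkylphenol; rest as in 23), via selenide 24 (not isolated), via selenoxide 25 (not isolated), via dienone 26 (not isolated)
Conditions: LiN(iPr)2, THF, −78 °C; PhSeBr; then H2O2, pyridine, CH2Cl2, 0 °C → rt
Reagents that add atoms: none
Why: Kinetic α′-deprotonation of the vinylogous ester, α-selenenylation and selenoxide syn-elimination towards the ring CH give the cross-conjugated 2,5-dienone, which is the keto tautomer of the ring D phenol and aromatises at once, erasing the ring CH stereocentre.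

Step 15
Reactants: 27 macrocyclic phenol
Product: 28 macrocyclic aryl triflate (ring D OTf in place of OH)
Conditions: Tf2O, pyridine, CH2Cl2, 0 °C
Reagents that add atoms: trifluoromethanesulfonic anhydride, FC(F)(F)S(=O)(=O)OS(=O)(=O)C(F)(F)F
Why: O-Sulfonylation of the only free hydroxyl, the new ring D phenol, gives the aryl triflate.

Step 16
Reactants: 28 macrocyclic aryl triflate
Product: 29 macrocyclic tetra-aryl ether with ring D as a 1,3-disubstituted benzene (TIPS ether, benzyl ether and ketal retained)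
Conditions: Pd(OAc)2 (cat.), dppf, HCO2H, Et3N, DMF, 70 °C
Reagents that add atoms: none
Why: Palladium-catalysed transfer hydrogenolysis of an aryl triflate (oxidative addition to zerovalent palladium, formate exchange, loss of CO2, reductive elimination of Ar–H) under homogeneous conditions that do not cleave benzyl ethers.

Step 17
Reactants: 29 macrocyclic TIPS ether
Product: 30 macrocyclic S alcohol (ring C 3-OBn and ring A diphenylmethylene ketal retained)
Conditions: Bu4NF, THF, rt
Reagents that add atoms: none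
Why: Fluoride-mediated desilylation driven by the Si–F bond releases the benzylic alcohol under non-acidic conditions while all phenols are still protected, so the S centre is not put at risk.

Step 18
Reactants: 30 macrocyclic S alcohol
Product: 31 CNP0333307.1
Conditions: H2 (1 atm), Pd/C, EtOAc/MeOH, rt
Reagents that add atoms: none
Why: Heterogeneous catalytic hydrogenolysis of the benzyl ether and of the diphenylmethylene ketal under neutral conditions, in which a secondary benzylic alcohol is normally retained, frees the three phenols.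

**Compound list**

1 | 2,3-dihydroxybenzaldehyde | O=Cc1cccc(O)c1O | starting material
2 | 3-(benzyloxy)-2-hydroxybenzaldehyde | O=Cc1cccc(OCc2ccccc2)c1O | intermediate
3 | 3-(benzyloxy)-2-[(4-methoxybenzyl)oxy]benzaldehyde | O=Cc1cccc(OCc2ccccc2)c1OCc1ccc(OC)cc1 | intermediate
4 | 1-(benzyloxy)-3-ethenyl-2-[(4-methoxybenzyl)oxy]benzene | C=Cc1cccc(OCc2ccccc2)c1OCc1ccc(OC)cc1 | intermediate
5 | 3,4,5-trihydroxybenzaldehyde | O=Cc1cc(O)c(O)c(O)c1 | starting material
6 | 7-hydroxy-2,2-diphenyl-1,3-benzodioxole-5-carbaldehyde | O=Cc1cc(O)c2OC(c3ccccc3)(c3ccccc3)Oc2c1 | intermediate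
7 | 1-bromo-4-iodobenzene | Brc1ccc(I)cc1 | starting material
8 | 7-(4-bromophenoxy)-2,2-diphenyl-1,3-benzodioxole-5-carbaldehyde | O=Cc1cc(Oc2ccc(Br)cc2)c2OC(c3ccccc3)(c3ccccc3)Oc2c1 | intermediate
9 | 9-{2-[3-(benzyloxy)-2-(4-methoxybenzyloxy)phenyl]ethyl}-9-borabicyclo[3.3.1]nonane (alkylborane) | C(Cc1cccc(OCc2ccccc2)c1OCc1ccc(OC)cc1)B1C2CCCC1CCC2 | intermediate
10 | Ar–CHO, 7-(4-{2-[3-(benzyloxy)-2-(4-methoxybenzyloxy)phenyl]ethyl}phenoxy)-2,2-diphenyl-1,3-benzodioxole-5-carbaldehyde | O=Cc1cc(Oc2ccc(CCc3cccc(OCc4ccccc4)c3OCc3ccc(OC)cc3)cc2)c2OC(c3ccccc3)(c3ccccc3)Oc2c1 | intermediate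
11 | diisopinocampheylborinate of 12 (borinate ester) | C=CC[C@H](OB([C@@H]1C[C@@H]2C[C@H]([C@H]1C)C2(C)C)[C@@H]1C[C@@H]2C[C@H]([C@H]1C)C2(C)C)c1cc(Oc2ccc(CCc3cccc(OCc4ccccc4)c3OCc3ccc(OC)cc3)cc2)c2OC(c3ccccc3)(c3ccccc3)Oc2c1 | intermediate
12 | (1S)-1-Ar-but-3-en-1-ol | C=CC[C@H](O)c1cc(Oc2ccc(CCc3cccc(OCc4ccccc4)c3OCc3ccc(OC)cc3)cc2)c2OC(c3ccccc3)(c3ccccc3)Oc2c1 | intermediate
13 | (1S)-1-Ar-1-(triisopropylsilyloxy)but-3-ene | C=CC[C@H](O[Si](C(C)C)(C(C)C)C(C)C)c1cc(Oc2ccc(CCc3cccc(OCc4ccccc4)c3OCc3ccc(OC)cc3)cc2)c2OC(c3ccccc3)(c3ccccc3)Oc2c1 | intermediate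
14 | methyl vinyl ketone (but-3-en-2-one) | CC(=O)C=C | starting material
15 | (3E,6S)-6-Ar-6-(triisopropylsilyloxy)hex-3-en-2-one | CC(=O)/C=C/C[C@H](O[Si](C(C)C)(C(C)C)C(C)C)c1cc(Oc2ccc(CCc3cccc(OCc4ccccc4)c3OCc3ccc(OC)cc3)cc2)c2OC(c3ccccc3)(c3ccccc3)Oc2c1 | intermediate
16 | diethyl malonate | CCOC(=O)CC(=O)OCC | starting material
17 | diethyl 2-[(6S)-6-Ar-2-oxo-6-(triisopropylsilyloxy)hexan-4-yl]malonate (Michael adduct, both C4 epimers) | CCOC(=O)C(C(=O)OCC)C(CC(C)=O)C[C@H](O[Si](C(C)C)(C(C)C)C(C)C)c1cc(Oc2ccc(CCc3cccc(OCc4ccccc4)c3OCc3ccc(OC)cc3)cc2)c2OC(c3ccccc3)(c3ccccc3)Oc2c1 | intermediate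
18 | ethyl 2,4-dioxo-6-[(2S)-2-Ar-2-(triisopropylsilyloxy)ethyl]cyclohexane-1-carboxylate (keto ester, ring epimers) | CCOC(=O)C1C(=O)CC(=O)CC1C[C@H](O[Si](C(C)C)(C(C)C)C(C)C)c1cc(Oc2ccc(CCc3cccc(OCc4ccccc4)c3OCc3ccc(OC)cc3)cc2)c2OC(c3ccccc3)(c3ccccc3)Oc2c1 | intermediate
19 | 2,4-dioxo-6-[(2S)-2-Ar-2-(triisopropylsilyloxy)ethyl]cyclohexane-1-carboxylic acid (keto acid, ring epimers) | OC(=O)C1C(=O)CC(=O)CC1C[C@H](O[Si](C(C)C)(C(C)C)C(C)C)c1cc(Oc2ccc(CCc3cccc(OCc4ccccc4)c3OCc3ccc(OC)cc3)cc2)c2OC(c3ccccc3)(c3ccccc3)Oc2c1 | intermediate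
20 | 5-[(2S)-2-Ar-2-(triisopropylsilyloxy)ethyl]cyclohexane-1,3-dione | O=C1CC(=O)CC(C1)C[C@H](O[Si](C(C)C)(C(C)C)C(C)C)c1cc(Oc2ccc(CCc3cccc(OCc4ccccc4)c3OCc3ccc(OC)cc3)cc2)c2OC(c3ccccc3)(c3ccccc3)Oc2c1 | intermediate
21 | 3-chloro-5-[(2S)-2-Ar-2-(triisopropylsilyloxy)ethyl]cyclohex-2-en-1-one, both C5 epimers | ClC1=CC(=O)CC(C1)C[C@H](O[Si](C(C)C)(C(C)C)C(C)C)c1cc(Oc2ccc(CCc3cccc(OCc4ccccc4)c3OCc3ccc(OC)cc3)cc2)c2OC(c3ccccc3)(c3ccccc3)Oc2c1 | intermediate
22 | 3-chloro-5-[(2S)-2-Ar′-2-(triisopropylsilyloxy)ethyl]cyclohex-2-en-1-one (free ring C 2-OH), both C5 epimers | ClC1=CC(=O)CC(C1)C[C@H](O[Si](C(C)C)(C(C)C)C(C)C)c1cc(Oc2ccc(CCc3cccc(OCc4ccccc4)c3O)cc2)c2OC(c3ccccc3)(c3ccccc3)Oc2c1 | intermediate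
23 | macrocyclic 3-aryloxycyclohex-2-en-1-one (ring C O2 on enone C3, side chain on enone C5, S carbinol as TIPS ether, ring C 3-OBn, ring A ketal), both C5 epimers | O=C1C=C2CC(C1)C[C@H](O[Si](C(C)C)(C(C)C)C(C)C)c1cc(Oc3ccc(CCc4cccc(OCc5ccccc5)c4O2)cc3)c3OC(c4ccccc4)(c4ccccc4)Oc3c1 | intermediate
24 | 6-(phenylselanyl) derivative of 23 (selenide; Se on the CH2 between C=O and the ring CH) | O=C1C=C2CC(C1[Se]c1ccccc1)C[C@H](O[Si](C(C)C)(C(C)C)C(C)C)c1cc(Oc3ccc(CCc4cccc(OCc5ccccc5)c4O2)cc3)c3OC(c4ccccc4)(c4ccccc4)Oc3c1 | intermediate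
25 | selenoxide of 24 | O=C1C=C2CC(C1[Se](=O)c1ccccc1)C[C@H](O[Si](C(C)C)(C(C)C)C(C)C)c1cc(Oc3ccc(CCc4cccc(OCc5ccccc5)c4O2)cc3)c3OC(c4ccccc4)(c4ccccc4)Oc3c1 | intermediate
26 | macrocyclic 3-aryloxy-5-alkylcyclohexa-2,5-dien-1-one (dienone) | O=C1C=C2CC(=C1)C[C@H](O[Si](C(C)C)(C(C)C)C(C)C)c1cc(Oc3ccc(CCc4cccc(OCc5ccccc5)c4O2)cc3)c3OC(c4ccccc4)(c4ccccc4)Oc3c1 | intermediate
27 | macrocyclic phenol (ring D: 1-OH, 3-O–ring C, 5-CH2; S carbinol as TIPS ether) | Oc1cc2cc(c1)C[C@H](O[Si](C(C)C)(C(C)C)C(C)C)c1cc(Oc3ccc(CCc4cccc(OCc5ccccc5)c4O2)cc3)c3OC(c4ccccc4)(c4ccccc4)Oc3c1 | intermediate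
28 | macrocyclic aryl triflate of 27 | FC(F)(F)S(=O)(=O)Oc1cc2cc(c1)C[C@H](O[Si](C(C)C)(C(C)C)C(C)C)c1cc(Oc3ccc(CCc4cccc(OCc5ccccc5)c4O2)cc3)c3OC(c4ccccc4)(c4ccccc4)Oc3c1 | intermediate
29 | macrocycle with ring D as 1,3-disubstituted benzene (S carbinol as TIPS ether, ring C 3-OBn, ring A ketal) | c1cc2cc(c1)C[C@H](O[Si](C(C)C)(C(C)C)C(C)C)c1cc(Oc3ccc(CCc4cccc(OCc5ccccc5)c4O2)cc3)c3OC(c4ccccc4)(c4ccccc4)Oc3c1 | intermediate
30 | macrocyclic S alcohol (ring C 3-OBn, ring A diphenylmethylene ketal) | c1cc2cc(c1)C[C@H](O)c1cc(Oc3ccc(CCc4cccc(OCc5ccccc5)c4O2)cc3)c3OC(c4ccccc4)(c4ccccc4)Oc3c1 | intermediate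
31 | CNP0333307.1, S carbinol | Oc1cc2cc(c1O)Oc1ccc(cc1)CCc1cccc(O)c1Oc1cccc(c1)C[C@@H]2O | target

**Step count and risks**

Total step count: 18. Longest linear sequence: 16 steps (from 1 through steps 1–3 and 6–18); the ring A branch (steps 4–5) joins at step 6.

The three steps most likely to fail:

Step 13 (macrocyclisation). Intermolecular etherification may outrun ring closure, so that dimers and oligomers grow while the conformer needed for the 18-membered ring is populated too rarely. The fallback replaces the phenoxide reservoir by a latent nucleophile. It sets out from 22, whose ring C phenol is silylated (TBSCl, imidazole, DMF) to the aryl tert-butyldimethylsilyl ether F1. CsF in DMF at 60 °C under high dilution then cleaves the aryl silyl ether slowly, much faster than the secondary TIPS ether. The caesium phenoxide is thus released one molecule at a time next to its own chloro-enone and closes to 23, where the route is rejoined.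

Step 10 (dione construction). Ethoxide may remove a γ-proton of enone 15, after which the dienolate expels the silanolate (vinylogous E1cB) to a styryl dienone; alternatively the Michael adduct may revert before it cyclises. The fallback avoids free base while the enone is present and needs no decarboxylation. It sets out from 15: uncatalysed Mukaiyama–Michael addition of 1-ethoxy-1-(trimethylsilyloxy)ethene in MeCN at 55 °C, followed by hydrolytic work-up, gives the δ-keto ester ethyl 3-[(2S)-2-Ar-2-(triisopropylsilyloxy)ethyl]-5-oxohexanoate F2. KOtBu in THF at 0 °C then closes the ring by intramolecular Claisen condensation of the methyl ketone enolate onto the ester, and the route is rejoined at dione 20.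

Step 14 (aromatisation). In one epimer of the constrained macrocycle the selenoxide may fail to reach the syn-periplanar geometry towards the ring CH, or selenium by-products may attack the electron-rich phenol as it forms. The fallback aromatises at the enol triflate level. It sets out from 23: LiN(iPr)2 and then PhNTf2 (THF, −78 °C) give the cross-conjugated cyclohexadienyl triflate F3. DDQ in toluene at rt dehydrogenates this cyclohexa-1,3-diene to the aryl triflate 28, where the route is rejoined; phenol 27 and step 15 are bypassed.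

Further compounds
F1 | step 13 | 3-chloro-5-[(2S)-2-aryl-2-(triisopropylsilyloxy)ethyl]cyclohex-2-en-1-one with the ring C 2-oxygen as tert-butyldimethylsilyl ether | ClC1=CC(=O)CC(C1)C[C@H](O[Si](C(C)C)(C(C)C)C(C)C)c1cc(Oc2ccc(CCc3cccc(OCc4ccccc4)c3O[Si](C)(C)C(C)(C)C)cc2)c2OC(c3ccccc3)(c3ccccc3)Oc2c1
F2 | step 10 | ethyl 3-[(2S)-2-Ar-2-(triisopropylsilyloxy)ethyl]-5-oxohexanoate | CCOC(=O)CC(CC(C)=O)C[C@H](O[Si](C(C)C)(C(C)C)C(C)C)c1cc(Oc2ccc(CCc3cccc(OCc4ccccc4)c3OCc3ccc(OC)cc3)cc2)c2OC(c3ccccc3)(c3ccccc3)Oc2c1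
F3 | step 14 | macrocyclic 3-aryloxy-5-alkylcyclohexa-1,3-dien-1-yl triflate (cross-conjugated dienyl triflate of 23) | FC(F)(F)S(=O)(=O)OC1=CC(CC2=C1)C[C@H](O[Si](C(C)C)(C(C)C)C(C)C)c1cc(Oc3ccc(CCc4cccc(OCc5ccccc5)c4O2)cc3)c3OC(c4ccccc4)(c4ccccc4)Oc3c1
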